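**Remark:** Compounds 1, 3, 9 and 13 are taken as purchasable. The carbinol carbon of 12 and C2 of 21 form as epimer mixtures and are left open in the SMILES, because steps 11 and 12 erase them.

## Retrosynthetic overview

- Ring letters: A, C, B are the benzo ring, pyran ring and aryl ring of the (3R)-isoflavan half (ring B is the central arene); D, E, F are the benzo ring, pyran ring and 3-aryl ring of the 3,4-diarylchroman half (ring E numbered O1, C2, C3, C4, C4a, C8a).
- Last disconnections: the four O-benzyl groups, and C2 of ring E taken back from CH2 to the lactol (chroman-2-ol) oxidation level.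
- Ring E is closed last and convergently: an amine-catalysed formal [4+2] joins an ortho-quinone methide (O1=C8a–C4a=C4 of ring D, with ring B on the methide carbon) to the enamine of a ring F arylacetaldehyde, forming O1–C2 and C3–C4 and setting C3 and C4.
- Enabling feature: the free phenol O1 on C8a of ring D lies ortho to the doubly benzylic carbinol carbon C4, which is pushed by the C7 benzyloxy group and by the ortho-methoxy and para-benzyloxy groups of ring B, so the carbinol ionises to the 1-oxadiene under weak acid; carrying C2 as an aldehyde makes C3 the nucleophile and reverses the regiochemistry an arylalkene would show.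
- Before that: the carbinol comes from the ring B aryllithium of a (3R)-5'-bromoisoflavan and a ring D salicylaldehyde; ring C is formed first (chalcone, oxidative 1,2-aryl shift to the isoflavone, transfer hydrogenation with dynamic kinetic resolution, deoxygenation), ring E last.

Key step: step 11

## Route

**Step 1**
Reactants: 1 5-bromo-2-hydroxy-4-methoxybenzaldehyde
Product: 2 2-(benzyloxy)-5-bromo-4-methoxybenzaldehyde
Conditions: BnBr, K2CO3, DMF, 60 °C
Reagents that add atoms: benzyl bromide, BrCc1ccccc1
Why: Williamson etherification of the phenoxide (SN2 on benzyl bromide) protects the ring B phenol; no stereocentre is formed.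

**Step 2**
Reactants: 2 2-(benzyloxy)-5-bromo-4-methoxybenzaldehyde; 3 1-[4-(benzyloxy)-2-hydroxyphenyl]ethan-1-one
Product: 4 (E)-3-[2-(benzyloxy)-5-bromo-4-methoxyphenyl]-1-[4-(benzyloxy)-2-hydroxyphenyl]prop-2-en-1-one
Conditions: KOH (aq.), EtOH, rt
Reagents that add atoms: none
Why: Claisen–Schmidt aldol condensation of the acetophenone enolate with the non-enolisable aldehyde, with dehydration to the thermodynamically favoured E-enone.

**Step 3**
Reactants: 4 the chalcone from step 2
Product: 6 7-(benzyloxy)-3-[2-(benzyloxy)-5-bromo-4-methoxyphenyl]-4H-chromen-4-one, via dimethyl acetal 5 (not isolated)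
Conditions: Tl(NO3)3·3H2O, MeOH/CH(OMe)3, rt; then 10% HCl, MeOH, reflux
Reagents that add atoms: none
Why: Oxidative 1,2-aryl migration of a chalcone with trivalent thallium (methoxythallation, shift of the electron-rich ring B aryl from the β- to the α-carbon with loss of monovalent thallium, acetal formation), followed by acid-promoted attack of the ortho-hydroxyl on the acetal carbon and loss of methanol, is the classical chalcone-to-isoflavone rearrangement and closes ring C.

**Step 4**
Reactants: 6 the isoflavone from step 3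
Product: 7 (3R,4R)-7-(benzyloxy)-3-[2-(benzyloxy)-5-bromo-4-methoxyphenyl]chroman-4-ol (cis)
Conditions: RuCl[(R,R)-TsDPEN](p-cymene) (2 mol%), HCO2H/Et3N (5:2), EtOAc, 40 °C
Reagents that add atoms: none
Why: Noyori–Ikariya asymmetric transfer hydrogenation under dynamic kinetic resolution: conjugate reduction gives the isoflavanone, whose C3 epimerises through the enol under Et3N, and the (R,R)-catalyst should reduce the 3R ketone selectively in the aryl ketone sense to the 4R alcohol, setting C3 (R) and C4 (R) as the cis isomer.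

**Step 5**
Reactants: 7 the cis-isoflavan-4-ol from step 4
Product: 8 (3R)-7-(benzyloxy)-3-[2-(benzyloxy)-5-bromo-4-methoxyphenyl]chroman
Conditions: Et3SiH, TFA, CH2Cl2, −40 → 0 °C
Reagents that add atoms: none
Why: Ionic hydrogenation (benzylic deoxygenation) through the C4 cation stabilised by the para C7 oxygen, which excess Et3SiH should trap faster than it eliminates, so that C3 keeps its R configuration and no new stereocentre arises.

**Step 6**
Reactants: 8 the bromoisoflavan from step 5; 9 4-(benzyloxy)-2-hydroxybenzaldehyde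
Product: 12 {4-(benzyloxy)-5-[(3R)-7-(benzyloxy)chroman-3-yl]-2-methoxyphenyl}[4-(benzyloxy)-2-hydroxyphenyl]methanol (both carbinol epimers), via aryllithium 10 (not isolated), via sodium 5-(benzyloxy)-2-formylphenolate 11 (not isolated)
Conditions: 8: n-BuLi, THF, −78 °C; 9: NaH, THF, 0 °C; combine, −78 → 0 °C; aq. NH4Cl; crude product used without silica gel chromatography
Reagents that add atoms: none
Why: Bromine–lithium exchange followed by 1,2-addition of the aryllithium to the aldehyde, whose acidic phenol is masked beforehand as the sodium phenoxide so that one equivalent of 10 suffices; the carbinol centre forms unselectively, which is harmless because it becomes planar in step 11.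

**Step 7**
Reactants: 13 2,6-dimethoxyphenol
Product: 14 2-(benzyloxy)-1,3-dimethoxybenzene
Conditions: BnBr, K2CO3, acetone, reflux
Reagents that add atoms: benzyl bromide, BrCc1ccccc1
Why: Williamson etherification protects the ring F phenol as the benzyl ether that is removed with the others at the end.

**Step 8**
Reactants: 14 2-(benzyloxy)-1,3-dimethoxybenzene
Product: 15 3-(benzyloxy)-2,4-dimethoxybenzaldehyde
Conditions: POCl3, DMF, 80 °C; then H2O
Reagents that add atoms: N,N-dimethylformamide, CN(C)C=O; water, O
Why: Vilsmeier–Haack formylation should occur para to one methoxy and ortho to the other (C4 and C6 are equivalent), the position para to the flanked, twisted benzyloxy group being less activated, as in the formylation of 1,2,3-trimethoxybenzene.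

**Step 9**
Reactants: 15 3-(benzyloxy)-2,4-dimethoxybenzaldehyde
Product: 16 2-(benzyloxy)-1,3-dimethoxy-4-(2-methoxyvinyl)benzene (E/Z mixture)
Conditions: Ph3P(CH2OMe)Cl, KOtBu, THF, 0 °C → rt
Reagents that add atoms: (methoxymethyl)triphenylphosphonium chloride, COC[P+](c1ccccc1)(c1ccccc1)c1ccccc1.[Cl-]
Why: Wittig methoxymethylenation (one-carbon homologation); the alkene geometry is irrelevant because both isomers hydrolyse to the same aldehyde.

**Step 10**
Reactants: 16 the enol ether from step 9
Product: 17 2-[3-(benzyloxy)-2,4-dimethoxyphenyl]acetaldehyde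
Conditions: 2 M HCl, THF, 50 °C; used at once
Reagents that add atoms: water, O
Why: Acid-catalysed enol ether hydrolysis (protonation at the benzylic carbon, hydration, loss of methanol) gives the arylacetaldehyde, which is used directly because it is prone to self-aldolisation.

**Step 11**
Reactants: 12 the ortho-hydroxy diarylcarbinol from step 6; 17 the arylacetaldehyde from step 10
Product: 21 (3R,4S)-7-(benzyloxy)-3-[3-(benzyloxy)-2,4-dimethoxyphenyl]-4-{4-(benzyloxy)-5-[(3R)-7-(benzyloxy)chroman-3-yl]-2-methoxyphenyl}chroman-2-ol (anomer mixture), via ortho-quinone methide 18 (not isolated), via catalyst enamine 19 (not isolated), via N,O-aminal cycloadduct 20 (not isolated)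
Conditions: (R)-α,α-diphenylprolinol trimethylsilyl ether (20 mol%), PhCO2H (20 mol%), toluene, 0 °C → rt; 17 used in excess (2 equiv)
Reagents that add atoms: none
Why: Benzoic acid assists dehydration of the push–pull carbinol 12 to the E-configured ortho-quinone methide 18 while the amine condenses with 17 to the E-enamine 19; the nucleophilic enamine carbon (future C3) adds to the electrophilic methide carbon (future C4), the phenolate oxygen O1 closes onto the iminium carbon (future C2) to give aminal 20, and the water released hydrolyses 20 to lactol 21 and returns the amine. The closest known reaction type is the amine-catalysed enamine/ortho-quinone methide formal [4+2] (Michael addition–hemiacetalisation, an inverse-electron-demand oxa-Diels–Alder reaction in its stepwise limit) of aldehydes with quinone methides generated in situ, together with the SN1-type α-alkylation of aldehydes by diarylcarbinols under amine/acid catalysis. Ring E closes by 6-exo-trig attack of O1 on the iminium carbon, and after hydrolysis re-closes as the hemiacetal in the same 6-exo-trig mode. C4 is controlled by the catalyst: the C(Ph)2OSiMe3 group blocks one face of the s-trans E-enamine, and a synclinal, endo-type approach of the E-quinone methide (carbonyl oxygen near nitrogen) to the open face should, by analogy with the established sense of this catalyst class with E-configured acceptors, give 4S with the (R)-amine; C3 is set R in the same event with the two aryl groups anti (trans), and as an epimerisable α-aryl aldehyde/lactol centre it would in any case settle in the trans-diequatorial arrangement. The step needs regioselectivity (O1 to C2, C4 to C3), secured by the aldehyde oxidation level at C2 that polarises the two-carbon partner as an enamine; cross-reaction over Friedel–Crafts self-alkylation, secured by the nucleophilicity and excess of the enamine; and facial selectivity at C4, which rests on the catalyst because the ring C stereocentre is too remote to help.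

**Step 12**
Reactants: 21 the lactol from step 11
Product: 22 (3R,4S)-7-(benzyloxy)-3-[3-(benzyloxy)-2,4-dimethoxyphenyl]-4-{4-(benzyloxy)-5-[(3R)-7-(benzyloxy)chroman-3-yl]-2-methoxyphenyl}chroman
Conditions: Et3SiH, BF3·OEt2, CH2Cl2, −78 → −20 °C
Reagents that add atoms: none
Why: Lactol deoxygenation by ionic hydrogenation: BF3·OEt2 ionises the anomeric hydroxyl to the cyclic aryloxocarbenium ion, which Et3SiH reduces at C2 without touching C3 or C4, and any C3 epimerisation through the open hydroxy-aldehyde can only favour the trans product.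

**Step 13**
Reactants: 22 the tetrabenzyl ether from step 12
Product: 23 (3R,4S)-3-(3-hydroxy-2,4-dimethoxyphenyl)-4-{4-hydroxy-5-[(3R)-7-hydroxychroman-3-yl]-2-methoxyphenyl}chroman-7-ol (target, CNP0202416.1)
Conditions: H2 (1 atm), 10% Pd/C, EtOAc/MeOH, rt
Reagents that add atoms: none
Why: Palladium-catalysed hydrogenolysis cleaves the four benzyl aryl ethers, while the ring ether C–O bonds and the doubly benzylic C4–H are not benzylic C–O bonds and should stay intact, so no stereocentre is touched.

## Compound list

1 | 5-bromo-2-hydroxy-4-methoxybenzaldehyde | O=Cc1cc(Br)c(OC)cc1O | starting material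
2 | 2-(benzyloxy)-5-bromo-4-methoxybenzaldehyde | O=Cc1cc(Br)c(OC)cc1OCc1ccccc1 | intermediate
3 | 1-[4-(benzyloxy)-2-hydroxyphenyl]ethan-1-one | CC(=O)c1ccc(OCc2ccccc2)cc1O | starting material
4 | (E)-3-[2-(benzyloxy)-5-bromo-4-methoxyphenyl]-1-[4-(benzyloxy)-2-hydroxyphenyl]prop-2-en-1-one | O=C(/C=C/c1cc(Br)c(OC)cc1OCc1ccccc1)c1ccc(OCc2ccccc2)cc1O | intermediate
5 | 1-[4-(benzyloxy)-2-hydroxyphenyl]-2-[2-(benzyloxy)-5-bromo-4-methoxyphenyl]-3,3-dimethoxypropan-1-one (racemic, not isolated) | COC(OC)C(C(=O)c1ccc(OCc2ccccc2)cc1O)c1cc(Br)c(OC)cc1OCc1ccccc1 | intermediate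
6 | 7-(benzyloxy)-3-[2-(benzyloxy)-5-bromo-4-methoxyphenyl]-4H-chromen-4-one | COc1cc(OCc2ccccc2)c(-c2coc3cc(OCc4ccccc4)ccc3c2=O)cc1Br | intermediate
7 | (3R,4R)-7-(benzyloxy)-3-[2-(benzyloxy)-5-bromo-4-methoxyphenyl]chroman-4-ol | COc1cc(OCc2ccccc2)c([C@@H]2COc3cc(OCc4ccccc4)ccc3[C@@H]2O)cc1Br | intermediate
8 | (3R)-7-(benzyloxy)-3-[2-(benzyloxy)-5-bromo-4-methoxyphenyl]chroman | COc1cc(OCc2ccccc2)c([C@@H]2COc3cc(OCc4ccccc4)ccc3C2)cc1Br | intermediate
9 | 4-(benzyloxy)-2-hydroxybenzaldehyde | O=Cc1ccc(OCc2ccccc2)cc1O | starting material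
10 | {4-(benzyloxy)-5-[(3R)-7-(benzyloxy)chroman-3-yl]-2-methoxyphenyl}lithium (not isolated) | COc1cc(OCc2ccccc2)c([C@@H]2COc3cc(OCc4ccccc4)ccc3C2)cc1[Li] | intermediate
11 | sodium 5-(benzyloxy)-2-formylphenolate (not isolated) | O=Cc1ccc(OCc2ccccc2)cc1[O-].[Na+] | intermediate
12 | {4-(benzyloxy)-5-[(3R)-7-(benzyloxy)chroman-3-yl]-2-methoxyphenyl}[4-(benzyloxy)-2-hydroxyphenyl]methanol (carbinol epimers) | COc1cc(OCc2ccccc2)c([C@@H]2COc3cc(OCc4ccccc4)ccc3C2)cc1C(O)c1ccc(OCc2ccccc2)cc1O | intermediate
13 | 2,6-dimethoxyphenol | COc1cccc(OC)c1O | starting material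
14 | 2-(benzyloxy)-1,3-dimethoxybenzene | COc1cccc(OC)c1OCc1ccccc1 | intermediate
15 | 3-(benzyloxy)-2,4-dimethoxybenzaldehyde | COc1ccc(C=O)c(OC)c1OCc1ccccc1 | intermediate
16 | 2-(benzyloxy)-1,3-dimethoxy-4-(2-methoxyvinyl)benzene (E/Z mixture) | COC=Cc1ccc(OC)c(OCc2ccccc2)c1OC | intermediate
17 | 2-[3-(benzyloxy)-2,4-dimethoxyphenyl]acetaldehyde | O=CCc1ccc(OC)c(OCc2ccccc2)c1OC | intermediate
18 | (6E)-3-(benzyloxy)-6-({4-(benzyloxy)-5-[(3R)-7-(benzyloxy)chroman-3-yl]-2-methoxyphenyl}methylidene)cyclohexa-2,4-dien-1-one (not isolated) | COc1cc(OCc2ccccc2)c([C@@H]2COc3cc(OCc4ccccc4)ccc3C2)cc1/C=C1\C=CC(OCc2ccccc2)=CC1=O | intermediate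
19 | (2R)-1-{(E)-2-[3-(benzyloxy)-2,4-dimethoxyphenyl]vinyl}-2-[diphenyl(trimethylsilyloxy)methyl]pyrrolidine (not isolated) | COc1ccc(/C=C/N2CCC[C@@H]2C(c2ccccc2)(c2ccccc2)O[Si](C)(C)C)c(OC)c1OCc1ccccc1 | intermediate
20 | (2S,3R,4S)-2-{(2R)-2-[diphenyl(trimethylsilyloxy)methyl]pyrrolidin-1-yl} analogue of 22, C2 drawn for the endo mode (not isolated) | COc1cc(OCc2ccccc2)c([C@@H]3COc4cc(OCc5ccccc5)ccc4C3)cc1[C@@H]1c2ccc(OCc3ccccc3)cc2O[C@H](N2CCC[C@@H]2C(c2ccccc2)(c2ccccc2)O[Si](C)(C)C)[C@H]1c1ccc(OC)c(OCc2ccccc2)c1OC | intermediate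
21 | (3R,4S)-7-(benzyloxy)-3-[3-(benzyloxy)-2,4-dimethoxyphenyl]-4-{4-(benzyloxy)-5-[(3R)-7-(benzyloxy)chroman-3-yl]-2-methoxyphenyl}chroman-2-ol (anomer mixture) | COc1cc(OCc2ccccc2)c([C@@H]3COc4cc(OCc5ccccc5)ccc4C3)cc1[C@@H]1c2ccc(OCc3ccccc3)cc2OC(O)[C@H]1c1ccc(OC)c(OCc2ccccc2)c1OC | intermediate
22 | (3R,4S)-7-(benzyloxy)-3-[3-(benzyloxy)-2,4-dimethoxyphenyl]-4-{4-(benzyloxy)-5-[(3R)-7-(benzyloxy)chroman-3-yl]-2-methoxyphenyl}chroman | COc1cc(OCc2ccccc2)c([C@@H]3COc4cc(OCc5ccccc5)ccc4C3)cc1[C@@H]1c2ccc(OCc3ccccc3)cc2OC[C@H]1c1ccc(OC)c(OCc2ccccc2)c1OC | intermediate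
23 | (3R,4S)-3-(3-hydroxy-2,4-dimethoxyphenyl)-4-{4-hydroxy-5-[(3R)-7-hydroxychroman-3-yl]-2-methoxyphenyl}chroman-7-ol | COc1cc(O)c([C@@H]2COc3cc(O)ccc3C2)cc1[C@@H]1c2ccc(O)cc2OC[C@H]1c1ccc(OC)c(O)c1OC | target

## Step count and risks

Total step count: 13. Longest linear sequence: 9 steps (steps 1–6, then 11–13); the ring F branch (steps 7–10) joins at step 11.

**Steps most likely to fail**

1. **Step 11.** The amine controls C4 only through the relative approach of enamine and quinone methide, so facial discrimination at the methide carbon may be insufficient. Self-aldolisation of 17 and Friedel–Crafts self-alkylation of the cation from 12 may also compete. If only the sense of induction is wrong, the enantiomeric amine is used. The fallback changes the mode of catalysis; it sets out from 17 and 12 and comes back at 21. Acid-catalysed condensation of 17 with benzyl carbamate (cat. TsOH, toluene, reflux with removal of water) should give benzyl (E)-{2-[3-(benzyloxy)-2,4-dimethoxyphenyl]vinyl}carbamate F1. A BINOL-derived chiral phosphoric acid (TRIP, 5–10 mol%, CH2Cl2, −20 °C, enantiomer chosen for 4S) then ionises 12 to the quinone methide. By binding the quinone methide oxygen and the carbamate N–H at the same time, it should steer an inverse-electron-demand oxa-Diels–Alder reaction to benzyl {(3R,4S)-7-(benzyloxy)-3-[3-(benzyloxy)-2,4-dimethoxyphenyl]-4-{4-(benzyloxy)-5-[(3R)-7-(benzyloxy)chroman-3-yl]-2-methoxyphenyl}chroman-2-yl}carbamate F2. Here the chiral acid addresses the methide face directly. Mild aqueous acid (aq. HCl, THF, 40 °C) hydrolyses the N,O-acetal of F2 to lactol 21.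

2. **Step 5.** The C4 cation may lose the C3 proton to the 2H-chromene and be reprotonated, which would erode the C3 configuration; it may also be intercepted by the neighbouring benzyloxy oxygen. The fallback sets C3 by catalyst instead of carrying it through a cation; it sets out from 7 and comes back at 8. MsCl and Et3N (CH2Cl2, 0 °C) convert 7 into (3R,4R)-7-(benzyloxy)-3-[2-(benzyloxy)-5-bromo-4-methoxyphenyl]chroman-4-yl methanesulfonate F3, which is not isolated. DBU then removes the C3 proton, which is anti to the leaving group in the cis isomer, to give 7-(benzyloxy)-3-[2-(benzyloxy)-5-bromo-4-methoxyphenyl]-2H-chromene F4. Asymmetric hydrogenation with [Ir(cod)(tBu-PHOX)]BArF under H2 (50 bar, CH2Cl2), with the ligand enantiomer chosen for 3R, should reduce the aryl-substituted alkene without touching the aryl bromide or the benzyl ethers and give 8.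

3. **Step 12.** The C2 oxocarbenium ion may lose the C3 proton to a 4H-chromene, whose reduction would place hydrogen on C3 from the face away from the C4 aryl group and lead to the cis isomer. The open hydroxy-aldehyde may also be reduced without ring closure. The fallback separates reduction from ring closure; it sets out from 21 and comes back at 22. NaBH4 (MeOH/THF, 0 °C) reduces the open-chain aldehyde tautomer of 21 to (2R,3S)-3-[4-(benzyloxy)-2-hydroxyphenyl]-2-[3-(benzyloxy)-2,4-dimethoxyphenyl]-3-{4-(benzyloxy)-5-[(3R)-7-(benzyloxy)chroman-3-yl]-2-methoxyphenyl}propan-1-ol F5. A Mitsunobu etherification (PPh3, DIAD, THF, 0 °C → rt) then closes ring E by 6-exo-tet attack of the phenol oxygen on the primary carbinol carbon, which touches no stereocentre, and gives 22.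

## Further compounds

F1 | step 11 | benzyl (E)-{2-[3-(benzyloxy)-2,4-dimethoxyphenyl]vinyl}carbamate | COc1ccc(/C=C/NC(=O)OCc2ccccc2)c(OC)c1OCc1ccccc1
F2 | step 11 | benzyl {(3R,4S)-7-(benzyloxy)-3-[3-(benzyloxy)-2,4-dimethoxyphenyl]-4-{4-(benzyloxy)-5-[(3R)-7-(benzyloxy)chroman-3-yl]-2-methoxyphenyl}chroman-2-yl}carbamate (C2 left open) | COc1cc(OCc2ccccc2)c([C@@H]3COc4cc(OCc5ccccc5)ccc4C3)cc1[C@@H]1c2ccc(OCc3ccccc3)cc2OC(NC(=O)OCc2ccccc2)[C@H]1c1ccc(OC)c(OCc2ccccc2)c1OC
F3 | step 5 | (3R,4R)-7-(benzyloxy)-3-[2-(benzyloxy)-5-bromo-4-methoxyphenyl]chroman-4-yl methanesulfonate | COc1cc(OCc2ccccc2)c([C@@H]2COc3cc(OCc4ccccc4)ccc3[C@@H]2OS(C)(=O)=O)cc1Br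
F4 | step 5 | 7-(benzyloxy)-3-[2-(benzyloxy)-5-bromo-4-methoxyphenyl]-2H-chromene | COc1cc(OCc2ccccc2)c(C2=Cc3ccc(OCc4ccccc4)cc3OC2)cc1Br
F5 | step 12 | (2R,3S)-3-[4-(benzyloxy)-2-hydroxyphenyl]-2-[3-(benzyloxy)-2,4-dimethoxyphenyl]-3-{4-(benzyloxy)-5-[(3R)-7-(benzyloxy)chroman-3-yl]-2-methoxyphenyl}propan-1-ol | COc1cc(OCc2ccccc2)c([C@@H]3COc4cc(OCc5ccccc5)ccc4C3)cc1[C@H](c1ccc(OCc2ccccc2)cc1O)[C@@H](CO)c1ccc(OC)c(OCc2ccccc2)c1OC
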